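**Retrosynthetic overview**
1. The γ-pyrone is made last. Breaking O1–C2 (a diketone enolate oxygen adds to a ketene-acetal carbon and MeO⁻ leaves) and C5–C6 leads back to acid 13 and the C6 block 17. This is the key step and it is new.
2. Acid 13 comes from the cis-fused δ-lactone 12. Allylic C–O hydrogenolysis turns the tether CH2–O into the side-chain C-methyl.
3. Lactone 12 comes from ester 11 by a desymmetrising intramolecular Heck reaction that sets both ring centres. Ester 11 comes from acid 10 and iodo-allylic alcohol 8 through a C–O ester bond (Mitsunobu).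
4. Acid 10 comes from 3,5-dimethylbenzoic acid by Birch reductive methylation. Alcohol 8 comes from (S)-but-3-yn-2-ol and propanal; the allenylzinc addition sets the side-chain centre.
5. Ring order: carbocycle (from the arene), then the temporary δ-lactone, then the γ-pyrone.

Assumption: short-lived organometallic species (acetylide, enolates, allenyl-Pd/Zn, alkyl-Pd) are described in the Why lines and not numbered, and (R)-BINAP is taken to select the ring alkene drawn (the other product is a separable diastereomer, and (S)-BINAP is equally available).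

Step 1
Reactants: 1 (S)-but-3-yn-2-ol
Product: 2 (S)-but-3-yn-2-yl methanesulfonate
Conditions: MsCl, Et3N, CH2Cl2, −78 → 0 °C
Reagents that add atoms: methanesulfonyl chloride, CS(=O)(=O)Cl
Why: O-sulfonylation (mesylate formation) does not touch the C–O bond, so the (S) centre is retained.

Step 2
Reactants: 2 (S)-but-3-yn-2-yl methanesulfonate, 3 propanal
Product: 4 (3S,4R)-4-methylhex-5-yn-3-ol (anti)
Conditions: Pd(OAc)2 (5 mol %), PPh3 (5 mol %), Et2Zn (3 equiv), THF, −78 → −20 °C; aq NH4Cl
Reagents that add atoms: none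
Why: Marshall–Tamaru propargylation: Pd(0) opens the mesylate anti (SN2′), Et2Zn converts the allenyl-Pd into a configurationally stable allenylzinc, and this adds to propanal syn through a cyclic SE2′ transition state, so the methyl-bearing carbon is set (R) with net inversion and the carbinol comes out anti (it is erased in step 12).

Step 3
Reactants: 4 (3S,4R)-4-methylhex-5-yn-3-ol
Product: 5 triethyl{[(3S,4R)-4-methylhex-5-yn-3-yl]oxy}silane
Conditions: TESCl, imidazole, CH2Cl2, 0 → 23 °C
Reagents that add atoms: chlorotriethylsilane, CC[Si](Cl)(CC)CC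
Why: Standard O-silylation masks the future ketone oxygen through the basic and organometallic steps and touches no stereocentre.

Step 4
Reactants: 5 triethyl{[(3S,4R)-4-methylhex-5-yn-3-yl]oxy}silane
Product: 6 (4R,5S)-4-methyl-5-(triethylsilyloxy)hept-2-yn-1-ol
Conditions: n-BuLi, THF, −78 °C; (CH2O)n, −78 → 23 °C; aq NH4Cl
Reagents that add atoms: formaldehyde (from paraformaldehyde), C=O
Why: Hydroxymethylation of a lithium acetylide adds the carbon that first carries the tether oxygen and later becomes the side-chain methyl.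

Step 5
Reactants: 6 (4R,5S)-4-methyl-5-(triethylsilyloxy)hept-2-yn-1-ol
Product: 8 (2E,4R,5S)-2-iodo-4-methyl-5-(triethylsilyloxy)hept-2-en-1-ol, via (2E,4R,5S)-4-methyl-2-(tributylstannyl)-5-(triethylsilyloxy)hept-2-en-1-ol 7 (not isolated)
Conditions: Bu3SnH, PdCl2(PPh3)2 (2 mol %), THF, 0 → 23 °C; then I2, CH2Cl2, 0 °C
Reagents that add atoms: tributyltin hydride, CCCC[SnH](CCCC)CCCC (Sn of 7 only); iodine, II
Why: Pd-catalysed syn-hydrostannation places tin on the alkyne carbon next to CH2OH (away from the branched C4) and iododestannylation proceeds with retention, which fixes the alkene geometry that ends as the (E)-trisubstituted side-chain alkene.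

Step 6
Reactants: 9 3,5-dimethylbenzoic acid
Product: 10 1,3,5-trimethylcyclohexa-2,5-diene-1-carboxylic acid (achiral)
Conditions: Li, NH3(l)/THF, −78 °C; MeI, −78 °C → rt; aq HCl
Reagents that add atoms: iodomethane, CI
Why: Birch reductive alkylation: the carboxylate directs 1,4-reduction and the resulting enediolate is C-methylated at C1, giving the quaternary carbon in a diene that still has a mirror plane.

Step 7
Reactants: 8 (2E,4R,5S)-2-iodo-4-methyl-5-(triethylsilyloxy)hept-2-en-1-ol, 10 1,3,5-trimethylcyclohexa-2,5-diene-1-carboxylic acid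
Product: 11 [(2E,4R,5S)-2-iodo-4-methyl-5-(triethylsilyloxy)hept-2-en-1-yl] 1,3,5-trimethylcyclohexa-2,5-diene-1-carboxylate
Conditions: PPh3, DIAD, THF, 0 → 23 °C
Reagents that add atoms: none
Why: Mitsunobu esterification forms the C–O tether by SN2 attack of the hindered carboxylate on the activated primary allylic alcohol, so no nucleophile has to reach the crowded carbonyl and no stereocentre is touched.

Step 8
Reactants: 11 [(2E,4R,5S)-2-iodo-4-methyl-5-(triethylsilyloxy)hept-2-en-1-yl] 1,3,5-trimethylcyclohexa-2,5-diene-1-carboxylate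
Product: 12 (4Z,4aR,8aR)-5,7,8a-trimethyl-4-[(2R,3S)-2-methyl-3-(triethylsilyloxy)pentylidene]-3,4,4a,8a-tetrahydro-1H-isochromen-1-one (cis-fused δ-lactone)
Conditions: Pd2(dba)3·CHCl3 (5 mol %), (R)-BINAP (12 mol %), Ag2CO3 (1.5 equiv), NMP, 60 °C
Reagents that add atoms: none
Why: Asymmetric intramolecular Mizoroki–Heck desymmetrisation of a cyclohexa-2,5-diene (cationic manifold): the 6-exo syn-carbopalladation can only occur on the ring face that carries the ester tether, so the alkenyl carbon ends cis to the acyl carbon, the ligand chooses one of the two ring alkenes and thereby sets both ring centres, and syn β-H elimination of the bis-allylic C–H gives the conjugated 1,3-diene.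

Step 9
Reactants: 12 cis-fused δ-lactone
Product: 13 (1R,6S)-1,3,5-trimethyl-6-[(2E,4R,5S)-4-methyl-5-(triethylsilyloxy)hept-2-en-2-yl]cyclohexa-2,4-diene-1-carboxylic acid
Conditions: Pd(PPh3)4 (5 mol %), LiBHEt3 (1.1 equiv), THF, 0 °C; cold 0.1 M HCl
Reagents that add atoms: none
Why: Pd-catalysed allylic hydrogenolysis (Tsuji–Trost ionisation of the allylic lactone followed by external hydride attack at the unhindered CH2 terminus) releases the carboxylate and turns CH2–O into CH3 while keeping the trisubstituted alkene and its geometry.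

Step 10
Reactants: 14 trimethyl orthopropionate, 15 propionyl chloride
Product: 17 1,1-dimethoxy-2-methylpent-1-en-3-one, via 1,1-dimethoxyprop-1-ene 16 (not isolated)
Conditions: TMSOTf, i-Pr2NEt (2.5 equiv), CH2Cl2, 0 → 23 °C; then EtCOCl, −78 → 0 °C
Reagents that add atoms: none
Why: Silyl-triflate-induced loss of MeOH from the orthoester gives the ketene acetal, which is C-acylated at its nucleophilic β-carbon and deprotonated by the amine to the acylketene acetal (ketene-acetal acylation).

Step 11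
Reactants: 13 (1R,6S)-1,3,5-trimethyl-6-[(2E,4R,5S)-4-methyl-5-(triethylsilyloxy)hept-2-en-2-yl]cyclohexa-2,4-diene-1-carboxylic acid, 17 1,1-dimethoxy-2-methylpent-1-en-3-one
Product: 20 2-methoxy-3,5-dimethyl-6-{(1R,6S)-1,3,5-trimethyl-6-[(2E,4R,5S)-4-methyl-5-(triethylsilyloxy)hept-2-en-2-yl]cyclohexa-2,4-dien-1-yl}-4H-pyran-4-one, via (1R,6S)-1,3,5-trimethyl-6-[(2E,4R,5S)-4-methyl-5-(triethylsilyloxy)hept-2-en-2-yl]cyclohexa-2,4-diene-1-carbonyl chloride 18 (not isolated), via 5,5-dimethoxy-2,4-dimethyl-1-{(1R,6S)-1,3,5-trimethyl-6-[(2E,4R,5S)-4-methyl-5-(triethylsilyloxy)hept-2-en-2-yl]cyclohexa-2,4-dien-1-yl}pent-4-ene-1,3-dione 19 (not isolated)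
Conditions: 13, Ghosez reagent, CH2Cl2, 0 °C; added to 17 (2.2 equiv)/LiHMDS (2.2 equiv), THF, −78 → 23 °C; AcOH quench, aq NH4Cl
Reagents that add atoms: 1-chloro-N,N,2-trimethylprop-1-en-1-amine (Ghosez reagent), CC(C)=C(Cl)N(C)C (Cl of 18 only)
Why: Proposed new method: the kinetic lithium enolate of acylketene acetal 17 (deprotonated at the ethyl CH2) is C-acylated by the non-enolisable acid chloride 18, a second equivalent of enolate deprotonates the 1,3-diketone 19, and the enolate oxygen next to the quaternary carbon closes the ring by 6-endo addition to the doubly oxygen-activated ketene-acetal carbon with loss of methoxide (new C–O bond O1–C2), which is driven by formation of the cross-conjugated pyrone, leaves exactly one OMe at C2 so that no separate regiochemically delicate O-methylation is needed, and touches no stereocentre; the closest known reaction types are the γ-pyrone synthesis by acylation of β-alkoxy-enone enolates with acid chlorides followed by oxa-Michael/β-elimination, and addition–elimination at α-oxoketene (dithio)acetals.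

Step 12
Reactants: 20 TES-protected pyrone
Product: 22 2-methoxy-3,5-dimethyl-6-{(1R,6S)-1,3,5-trimethyl-6-[(2E,4R)-4-methyl-5-oxohept-2-en-2-yl]cyclohexa-2,4-dien-1-yl}-4H-pyran-4-one (target), via 6-{(1R,6S)-6-[(2E,4R,5S)-5-hydroxy-4-methylhept-2-en-2-yl]-1,3,5-trimethylcyclohexa-2,4-dien-1-yl}-2-methoxy-3,5-dimethyl-4H-pyran-4-one 21 (not isolated)
Conditions: IBX (4 equiv), DMSO, 23 → 40 °C
Reagents that add atoms: none
Why: IBX in DMSO cleaves the TES ether and oxidises the freed secondary alcohol in the same flask (hypervalent-iodine oxidation) under base-free conditions, so the α-stereocentre of the β,γ-unsaturated ketone is neither epimerised nor conjugated.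

**Compound list**
1 | (S)-but-3-yn-2-ol | O[C@@H](C)C#C | starting material
2 | (S)-but-3-yn-2-yl methanesulfonate | CS(=O)(=O)O[C@@H](C)C#C | intermediate
3 | propanal | CCC=O | starting material
4 | (3S,4R)-4-methylhex-5-yn-3-ol | CC[C@H](O)[C@H](C)C#C | intermediate
5 | triethyl{[(3S,4R)-4-methylhex-5-yn-3-yl]oxy}silane | CC[C@H](O[Si](CC)(CC)CC)[C@H](C)C#C | intermediate
6 | (4R,5S)-4-methyl-5-(triethylsilyloxy)hept-2-yn-1-ol | CC[C@H](O[Si](CC)(CC)CC)[C@H](C)C#CCO | intermediate
7 | (2E,4R,5S)-4-methyl-2-(tributylstannyl)-5-(triethylsilyloxy)hept-2-en-1-ol | CC[C@H](O[Si](CC)(CC)CC)[C@H](C)/C=C(\CO)[Sn](CCCC)(CCCC)CCCC | intermediate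
8 | (2E,4R,5S)-2-iodo-4-methyl-5-(triethylsilyloxy)hept-2-en-1-ol | CC[C@H](O[Si](CC)(CC)CC)[C@H](C)/C=C(\CO)I | intermediate
9 | 3,5-dimethylbenzoic acid | Cc1cc(C)cc(C(O)=O)c1 | starting material
10 | 1,3,5-trimethylcyclohexa-2,5-diene-1-carboxylic acid | CC1=CC(C)(C(O)=O)C=C(C)C1 | intermediate
11 | [(2E,4R,5S)-2-iodo-4-methyl-5-(triethylsilyloxy)hept-2-en-1-yl] 1,3,5-trimethylcyclohexa-2,5-diene-1-carboxylate | CC[C@H](O[Si](CC)(CC)CC)[C@H](C)/C=C(\COC(=O)C1(C)C=C(C)CC(C)=C1)I | intermediate
12 | (4Z,4aR,8aR)-5,7,8a-trimethyl-4-[(2R,3S)-2-methyl-3-(triethylsilyloxy)pentylidene]-3,4,4a,8a-tetrahydro-1H-isochromen-1-one | CC[C@H](O[Si](CC)(CC)CC)[C@H](C)/C=C2/[C@H]1C(C)=CC(C)=C[C@@]1(C)C(=O)OC2 | intermediate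
13 | (1R,6S)-1,3,5-trimethyl-6-[(2E,4R,5S)-4-methyl-5-(triethylsilyloxy)hept-2-en-2-yl]cyclohexa-2,4-diene-1-carboxylic acid | CC[C@H](O[Si](CC)(CC)CC)[C@H](C)/C=C(\C)[C@H]1C(C)=CC(C)=C[C@@]1(C)C(O)=O | intermediate
14 | trimethyl orthopropionate (1,1,1-trimethoxypropane) | CCC(OC)(OC)OC | starting material
15 | propionyl chloride | CCC(Cl)=O | starting material
16 | 1,1-dimethoxyprop-1-ene | CC=C(OC)OC | intermediate
17 | 1,1-dimethoxy-2-methylpent-1-en-3-one | CCC(=O)C(C)=C(OC)OC | intermediate
18 | (1R,6S)-1,3,5-trimethyl-6-[(2E,4R,5S)-4-methyl-5-(triethylsilyloxy)hept-2-en-2-yl]cyclohexa-2,4-diene-1-carbonyl chloride | CC[C@H](O[Si](CC)(CC)CC)[C@H](C)/C=C(\C)[C@H]1C(C)=CC(C)=C[C@@]1(C)C(Cl)=O | intermediate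
19 | 5,5-dimethoxy-2,4-dimethyl-1-{(1R,6S)-1,3,5-trimethyl-6-[(2E,4R,5S)-4-methyl-5-(triethylsilyloxy)hept-2-en-2-yl]cyclohexa-2,4-dien-1-yl}pent-4-ene-1,3-dione (C2 epimers, largely enolised) | CC[C@H](O[Si](CC)(CC)CC)[C@H](C)/C=C(\C)[C@H]1C(C)=CC(C)=C[C@@]1(C)C(=O)C(C)C(=O)C(C)=C(OC)OC | intermediate
20 | 2-methoxy-3,5-dimethyl-6-{(1R,6S)-1,3,5-trimethyl-6-[(2E,4R,5S)-4-methyl-5-(triethylsilyloxy)hept-2-en-2-yl]cyclohexa-2,4-dien-1-yl}-4H-pyran-4-one | CC[C@H](O[Si](CC)(CC)CC)[C@H](C)/C=C(\C)[C@H]1C(C)=CC(C)=C[C@@]1(C)c1oc(OC)c(C)c(=O)c1C | intermediate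
21 | 6-{(1R,6S)-6-[(2E,4R,5S)-5-hydroxy-4-methylhept-2-en-2-yl]-1,3,5-trimethylcyclohexa-2,4-dien-1-yl}-2-methoxy-3,5-dimethyl-4H-pyran-4-one | CC[C@H](O)[C@H](C)/C=C(\C)[C@H]1C(C)=CC(C)=C[C@@]1(C)c1oc(OC)c(C)c(=O)c1C | intermediate
22 | 2-methoxy-3,5-dimethyl-6-{(1R,6S)-1,3,5-trimethyl-6-[(2E,4R)-4-methyl-5-oxohept-2-en-2-yl]cyclohexa-2,4-dien-1-yl}-4H-pyran-4-one | CCC(=O)[C@H](C)/C=C(\C)[C@H]1C(C)=CC(C)=C[C@@]1(C)c1oc(OC)c(C)c(=O)c1C | target

**Totals**
Total step count: 12.
Longest linear sequence: 10 steps (1, 2, 3, 4, 5, 7, 8, 9, 11, 12).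

**Three steps most likely to fail**

Step 11 (the proposed new step). The hindered acid chloride may O-acylate the enolate of 17, or 19 may lose MeOH in the wrong sense.
The fallback uses only known chemistry, sets out from 18 and comes back at 20. Acid chloride 18 is added to the dianion of commercial methyl 2-methyl-3-oxopentanoate (NaH, then n-BuLi, THF, −78 °C). This gives methyl 2,4-dimethyl-3,5-dioxo-5-{(1R,6S)-1,3,5-trimethyl-6-[(2E,4R,5S)-4-methyl-5-(triethylsilyloxy)hept-2-en-2-yl]cyclohexa-2,4-dien-1-yl}pentanoate F1. DBU in toluene closes it by lactonisation to 4-hydroxy-3,5-dimethyl-6-{(1R,6S)-1,3,5-trimethyl-6-[(2E,4R,5S)-4-methyl-5-(triethylsilyloxy)hept-2-en-2-yl]cyclohexa-2,4-dien-1-yl}-2H-pyran-2-one F2. MeOTf in CH2Cl2 then methylates the lactone carbonyl oxygen of the neutral pyrone to give 20.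

Step 8. The ester tether must adopt its less favoured conformation, the insertion meets a trisubstituted alkene next to a quaternary carbon, β-H elimination could go to the methyl group, and the ligand may discriminate the two ring alkenes poorly.
The fallback sets out from 6 and 10 and comes back at 12. It replaces oxidative addition of a vinyl iodide by a hydropalladation-initiated enyne cycloisomerisation (Alder-ene type). Mitsunobu esterification of 6 with 10 gives [(4R,5S)-4-methyl-5-(triethylsilyloxy)hept-2-yn-1-yl] 1,3,5-trimethylcyclohexa-2,5-diene-1-carboxylate F3. Pd(OAc)2 with N,N′-bis(benzylidene)ethylenediamine in benzene at 60 °C cyclises F3 to 12 and its ring diastereomer, which are separated by chromatography using the side-chain centres as the resolving handle.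

Step 9. LiBHEt3 may attack the lactone carbonyl, or hydride may be delivered to the inner allyl terminus and give the exo-methylene isomer.
The fallback sets out from 12 and comes back at 13. PhSeNa (from PhSeSePh and NaBH4, DMF) opens the lactone by SN2 attack at the allylic CH2–O carbon. This gives (1R,6S)-1,3,5-trimethyl-6-[(2Z,4R,5S)-4-methyl-1-(phenylselanyl)-5-(triethylsilyloxy)hept-2-en-2-yl]cyclohexa-2,4-diene-1-carboxylic acid F4. Bu3SnH with Et3B/air then removes selenium by a radical chain, and H-abstraction at the primary terminus of the allyl radical gives 13.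

**Further compounds**
F1 | step 11 | methyl 2,4-dimethyl-3,5-dioxo-5-{(1R,6S)-1,3,5-trimethyl-6-[(2E,4R,5S)-4-methyl-5-(triethylsilyloxy)hept-2-en-2-yl]cyclohexa-2,4-dien-1-yl}pentanoate | CC[C@H](O[Si](CC)(CC)CC)[C@H](C)/C=C(\C)[C@H]1C(C)=CC(C)=C[C@@]1(C)C(=O)C(C)C(=O)C(C)C(=O)OC
F2 | step 11 | 4-hydroxy-3,5-dimethyl-6-{(1R,6S)-1,3,5-trimethyl-6-[(2E,4R,5S)-4-methyl-5-(triethylsilyloxy)hept-2-en-2-yl]cyclohexa-2,4-dien-1-yl}-2H-pyran-2-one | CC[C@H](O[Si](CC)(CC)CC)[C@H](C)/C=C(\C)[C@H]1C(C)=CC(C)=C[C@@]1(C)c1oc(=O)c(C)c(O)c1C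
F3 | step 8 | [(4R,5S)-4-methyl-5-(triethylsilyloxy)hept-2-yn-1-yl] 1,3,5-trimethylcyclohexa-2,5-diene-1-carboxylate | CC[C@H](O[Si](CC)(CC)CC)[C@H](C)C#CCOC(=O)C1(C)C=C(C)CC(C)=C1
F4 | step 9 | (1R,6S)-1,3,5-trimethyl-6-[(2Z,4R,5S)-4-methyl-1-(phenylselanyl)-5-(triethylsilyloxy)hept-2-en-2-yl]cyclohexa-2,4-diene-1-carboxylic acid | CC[C@H](O[Si](CC)(CC)CC)[C@H](C)/C=C(\C[Se]c1ccccc1)[C@H]1C(C)=CC(C)=C[C@@]1(C)C(O)=O
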